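0.00902 M of target is the reading of the crossing amount of the red run: the c(target) at which the target-driven rate (autocatalysis), growth constant times c(target), equals the slow background rate.

| flask | starting material | reagent | time |
|---|---|---|---|
| red | 1.00 M | 3.00 M |  |
| grey | 1.50 M | 3.00 M |  |
| violet | 0.600 M | 2.60 M | 16 min |

| run | time / min | [target] / M |
|---|---|---|
| red run | 0.71 | 0 |
| red run | 2.2 | 0.012 |
| red run | 4.1 | 0.014 |
| red run | 6.5 | 0.061 |
| red run | 9.3 | 0.177 |
| red run | 13 | 0.466 |
| red run | 16 | 0.645 |
| grey run | 0.71 | 0.006 |
| grey run | 2.2 | 0.016 |
| grey run | 4.1 | 0.023 |
| grey run | 6.5 | 0.149 |
| grey run | 9.3 | 0.392 |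
| grey run | 13 | 0.914 |
| grey run | 16 | 1.142 |

(standard deviation of a reading: 0.01 M)

1. order of the initial rate in [starting material], near the charge of the red run, the rate being that where two percent of its starting material are target (one fixed amount of target, the same in the runs compared)
2. target in the violet run at 16 min, as a share of the starting material charged

- Overall: starting material + reagent -> target.
- Constant volume, constant temperature.
- The analysis sees a species whether free or bound.
- "The second partner" is reagent.
- An order is taken over about fifteen percent of the charge, up and down.

1. Reading the red run. The background reads 0.00341 M min⁻¹, from the reading at 4.1 min. The growth constant reads 0.379 min⁻¹, the slope of ln(c(target)/unconverted charge) from 9.3 min to 13 min. The crossing is rough: that background reading of 0.014 M carries a scatter of 0.01 M.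

2. Turning up the starting material. In the grey run the background reads 0.00561 M min⁻¹, 1.65 times the red value, while the growth constant reads 0.401 min⁻¹, 1.06 times. The grey crossing is 0.0140 M. In my reckoning the rate at a fixed c(target) is the growth constant times the sum of that c(target) and the crossing. At 0.0200 M, which lies above the red crossing, this gives 0.0110 M min⁻¹ for red and 0.0136 M min⁻¹ for grey. My order over that wide step is 0.532.

3. Turning down the reagent and the starting material together, as the violet run does. The crossing as a share of the charge reads 0.902 % in red and 0.933 % in grey, so I carry that share to the violet run and let the growth constant move the curve. Scaling it with the starting material as read, and assuming first order in the untested reagent, gives 0.305 min⁻¹. Shifting the red logit at 16 min accordingly gives −0.578, which is 36.0 %.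

4. The forecast gives 0.6 and 36 %, on the ground that “the autocatalytic part is therefore about zero order and the background about first order”. My order lies below its value.

5. The flask gives an order of 0.62 and 34.8 % in the violet run.

    starting material ⇌ intermediate + by-product (0.03690 min⁻¹, 0.008760 M⁻¹ min⁻¹)
    intermediate + reagent → target (0.02070 M⁻¹ min⁻¹)
    2 starting material ⇌ idle substrate dimer, settled at all times (0.3660 M⁻¹)
    starting material + reagent + target → 2 target (0.1842 M⁻² min⁻¹)

Both forecast values lie within their margins. The apparent order in reagent early in the red run is 0.75, lower than the first order assumed. The crossing gives 0.0110 M min⁻¹ for the red run at the fixed amount of target, where the flask has 0.012 M min⁻¹. For the grey run, 0.0140 M gives 0.0136 M min⁻¹, where the flask has 0.015 M min⁻¹.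

All runs are calculated for substances that don't exist.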